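**Plan**

1. Last cut: the seven aryl O–CH3 bonds (global demethylation of 25). Ring A is the benzene ring of the dihydrobenzofuran whose C3 is the sp3 CH of the seven-membered ring; ring B is the benzene ring that carries the second dihydrobenzofuran.
2. Main cut: two bonds of the seven-membered ring, alkene CH to C4 of the ring-A benzofuran unit, and C3 of that unit to ring B. This gives flat, achiral 4-iodo-2-arylbenzofuran 8 and enantiopure ortho-bromo 1,1-diarylethene 23. Enabling feature: C3 of the ring-A dihydrobenzofuran lies peri to C4 (the ring-A carbon bearing the alkene CH), and H-2/H-3 are trans, which is what syn delivery of aryl and hydrogen across the C2=C3 bond of a 2-arylbenzofuran gives.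
3. 23 is cut at O1–C2 and C2–C3 of the ring-B dihydrobenzofuran ([4+1] of an ortho-quinone methide with a 4-methoxybenzylidene sulfur ylide); 8 is cut at C2=C3 (intramolecular Wittig). Both arise from salicylaldehyde 2.
4. Forward ring order: furan ring of 8; dihydrofuran ring on ring B (23); then, in one pot, the seven-membered ring and both sp3 centres of the ring-A dihydrofuran (25); then 26.
5. Stereochemistry: C2/C3 (R,R) on ring B from the chiral sulfonium ylide, trans by anti addition and SN2 closure. C3/C2 (S,S) on ring A from facial control by the chiral bisphosphine–palladium aryl and from syn aryl/hydride delivery.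

Key step: step 13

Assumption: the facial sense of sulfide 16 in step 12 and of BINAP in step 13 is established on the first run, and the route is written for the enantiomers that deliver 23 and 25; both antipodes of each are equally available.

**Step 1**
Reactants: 1 2-bromo-4,6-dimethoxybenzaldehyde
Product: 2 2-bromo-6-hydroxy-4-methoxybenzaldehyde
Conditions: BCl3 (1.1 equiv), CH2Cl2, −78 → 0 °C; aqueous work-up
Reagents that add atoms: none
Why: Boron chelated between the formyl oxygen and the ortho methoxy group should cleave only that methyl ether (chelation-controlled selective O-demethylation), leaving the para methoxy group, bromide and aldehyde intact.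

**Step 2**
Reactants: 2 2-bromo-6-hydroxy-4-methoxybenzaldehyde
Product: 3 3-bromo-2-(hydroxymethyl)-5-methoxyphenol
Conditions: NaBH4, MeOH, 0 °C
Reagents that add atoms: none
Why: Borohydride reduction of the aryl aldehyde should give the salicyl alcohol without touching the aryl bromide.

**Step 3**
Reactants: 3 3-bromo-2-(hydroxymethyl)-5-methoxyphenol
Product: 4 [(2-bromo-6-hydroxy-4-methoxyphenyl)methyl]triphenylphosphonium bromide
Conditions: PPh3·HBr, MeCN, reflux
Reagents that add atoms: triphenylphosphine hydrobromide [Br-].c1ccc(cc1)[PH+](c1ccccc1)c1ccccc1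
Why: The ortho-hydroxybenzyl alcohol ionises readily under HBr and the benzylic cation is captured by triphenylphosphine (standard phosphonium salt formation from salicyl alcohols).

**Step 4**
Reactants: 4 [(2-bromo-6-hydroxy-4-methoxyphenyl)methyl]triphenylphosphonium bromide; 5 4-methoxybenzoyl chloride
Product: 7 4-bromo-6-methoxy-2-(4-methoxyphenyl)-1-benzofuran, via acyloxybenzyl phosphonium salt 6 (not isolated)
Conditions: Et3N (3 equiv), toluene, reflux
Reagents that add atoms: none
Why: O-acylation of the phenol followed by ylide formation and intramolecular Wittig reaction onto the ester carbonyl is an established route to 2-arylbenzofurans and tolerates the aryl bromide.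

**Step 5**
Reactants: 7 4-bromo-6-methoxy-2-(4-methoxyphenyl)-1-benzofuran
Product: 8 4-iodo-6-methoxy-2-(4-methoxyphenyl)-1-benzofuran
Conditions: NaI (2 equiv), CuI (10 mol%), trans-N,N′-dimethylcyclohexane-1,2-diamine (20 mol%), 1,4-dioxane, 110 °C
Reagents that add atoms: sodium iodide [Na+].[I-]
Why: Copper-catalysed aromatic Finkelstein exchange, driven by precipitation of NaBr, should convert the bromide into the iodide needed for halogen differentiation in step 13.

**Step 6**
Reactants: 2 2-bromo-6-hydroxy-4-methoxybenzaldehyde; 9 4-methoxyphenylmagnesium bromide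
Product: 10 3-bromo-2-[hydroxy(4-methoxyphenyl)methyl]-5-methoxyphenol (racemic)
Conditions: 9 (2.3 equiv), THF, −78 → 0 °C; aqueous NH4Cl
Reagents that add atoms: none
Why: Grignard addition to the aldehyde after deprotonation of the phenol by the first equivalent; the new carbinol centre is removed in step 7, so its configuration is irrelevant.

**Step 7**
Reactants: 10 3-bromo-2-[hydroxy(4-methoxyphenyl)methyl]-5-methoxyphenol
Product: 11 (2-bromo-6-hydroxy-4-methoxyphenyl)(4-methoxyphenyl)methanone
Conditions: MnO2 (activated, excess), CH2Cl2, room temperature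
Reagents that add atoms: none
Why: Activated MnO2 selectively oxidises the doubly benzylic alcohol to the ortho-hydroxybenzophenone in the presence of the free phenol.

**Step 8**
Reactants: 11 (2-bromo-6-hydroxy-4-methoxyphenyl)(4-methoxyphenyl)methanone
Product: 13 3-bromo-5-methoxy-2-[1-(4-methoxyphenyl)ethenyl]phenol, via tertiary carbinol 12 (not isolated)
Conditions: MeMgBr (3 equiv), THF, 0 °C → room temperature; aqueous NH4Cl; crude carbinol, pyridinium p-toluenesulfonate (cat.), toluene, 50 °C
Reagents that add atoms: methylmagnesium bromide C[Mg]Br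
Why: The small methyl Grignard reagent adds to the hindered, magnesium-chelated ketone, and the tertiary bis-benzylic carbinol next to a phenol should lose water under mild acid to give the 1,1-diarylethene (Grignard addition then dehydration).

**Step 9**
Reactants: 13 3-bromo-5-methoxy-2-[1-(4-methoxyphenyl)ethenyl]phenol
Product: 14 4-bromo-2-hydroxy-6-methoxy-3-[1-(4-methoxyphenyl)ethenyl]benzaldehyde
Conditions: MgCl2 (anhydrous), Et3N, (CH2O)n, MeCN, reflux
Reagents that add atoms: paraformaldehyde (as formaldehyde) C=O
Why: Magnesium phenoxide-directed ortho-formylation is ortho-specific, and the only free ortho position is the carbon between OH and OMe, so the aldehyde should enter there and not para to the phenol.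

**Step 10**
Reactants: 14 4-bromo-2-hydroxy-6-methoxy-3-[1-(4-methoxyphenyl)ethenyl]benzaldehyde
Product: 15 tert-butyl 3-bromo-6-formyl-5-methoxy-2-[1-(4-methoxyphenyl)ethenyl]phenyl carbonate
Conditions: Boc2O, DMAP (cat.), iPr2NEt, CH2Cl2, 0 °C → room temperature
Reagents that add atoms: di-tert-butyl dicarbonate CC(C)(C)OC(=O)OC(=O)OC(C)(C)C
Why: DMAP-catalysed O-acylation of the phenol installs the carbonate that later serves as the leaving group for ortho-quinone methide formation.

**Step 11**
Reactants: 16 isothiocineole; 17 4-methoxybenzyl bromide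
Product: 18 6-(4-methoxybenzyl)-4,7,7-trimethyl-6-thiabicyclo[3.2.1]octan-6-ium trifluoromethanesulfonate
Conditions: LiOTf, CH2Cl2/H2O, room temperature
Reagents that add atoms: lithium trifluoromethanesulfonate [Li+].[O-]S(=O)(=O)C(F)(F)F
Why: S-alkylation of the bicyclic sulfide on its exposed lone pair, with anion exchange to the non-nucleophilic triflate, should give a single sulfonium diastereomer (sulfonium salt formation).

**Step 12**
Reactants: 15 tert-butyl 3-bromo-6-formyl-5-methoxy-2-[1-(4-methoxyphenyl)ethenyl]phenyl carbonate; 19 3,5-dimethoxyphenylmagnesium chloride; 18 the sulfonium triflate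
Product: 23 (2R,3R)-6-bromo-3-(3,5-dimethoxyphenyl)-4-methoxy-2-(4-methoxyphenyl)-7-[1-(4-methoxyphenyl)ethenyl]-2,3-dihydro-1-benzofuran, via chloromagnesium phenoxide carbonate 20 (not isolated), via ortho-quinone methide 21 (not isolated), via sulfonium ylide 22 (not isolated)
Conditions: 19 (1.05 equiv), THF, −78 °C; then transfer into 22 [from 18 (1.3 equiv, whichever enantiomer gives the (2R,3R) product), LiN(SiMe3)2 (1.25 equiv), THF/CH2Cl2, −78 °C]; −78 → 0 °C
Reagents that add atoms: none
Why: Proposed new method: aryl addition to the aldehyde gives an alkoxide that takes the tert-butoxycarbonyl group from the neighbouring phenol oxygen (20), the magnesium phenoxide expels tert-butyl carbonate to form ortho-quinone methide 21 below 0 °C, ylide 22 adds through its unshielded face to the methide carbon, and the phenoxide closes the ring by 5-exo-tet displacement of the sulfide with inversion, the anti betaine giving the trans (2R,3R) product with both centres set by the chiral sulfide; the closest known reaction types are the [4+1] annulation of ortho-quinone methides with stabilised sulfur ylides, ortho-quinone methide generation by carbonate transfer after organometallic addition, and asymmetric benzylidene transfer from sulfonium salts of this sulfide to aldehydes and imines.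

**Step 13**
Reactants: 8 4-iodo-6-methoxy-2-(4-methoxyphenyl)-1-benzofuran; 23 the (2R,3R)-bromo dihydrobenzofuran
Product: 25 hepta-O-methyl ether of 26 (ring-A dihydrobenzofuran 2S,3S; ring-B dihydrobenzofuran 2R,3R), via Z-triarylethene 24 (not isolated)
Conditions: Pd(OAc)2 (10 mol%), Bu4NCl, NaHCO3, DMF, 80 °C; then BINAP (20 mol%, using the enantiomer that gives 2S,3S on ring A), HCO2Na (slow addition), 100 °C
Reagents that add atoms: none
Why: Proposed new method: zerovalent palladium inserts into the C4–I bond of 8 (the C–Br bond of 23 should be inert at 80 °C without phosphine), carbopalladation of the terminal CH2 of the 1,1-diarylethene and β-hydride elimination form the alkene CH–ring A bond and give Z-triarylethene 24, in which the brominated carbon of ring B sits over benzofuran C3 as the ortho carbons of a cis-stilbene do; after BINAP and formate are added, the metal inserts into C–Br, adds syn across the benzofuran C3=C2 bond, and the benzylic α-oxygenated alkylpalladium, which has no syn β-hydrogen, is intercepted by formate (decarboxylation, then C–H reductive elimination with retention). The closest known reaction types are the Heck arylation of 1,1-diarylethenes and the intramolecular dearomative reductive Heck reaction of benzofurans and indoles; their one-pot union as a formal [4+3] annulation and the seven-membered closure are new. The seven-membered ring closes by 7-exo-trig carbopalladation (new C–C bond to C3, palladium leaving the ring on C2). C3 of the new dihydrobenzofuran is set by which face of the flat benzofuran the BINAP–palladium aryl attacks (catalyst control; the remote centres of 23 make a wrong-face product a separable diastereomer), and C2 follows from C3 because aryl and hydrogen arrive on the same face, which is the trans-2,3 relationship of the target. The step needs chemoselectivity (iodide before bromide, Heck before hydride capture), secured by the halogen pair and by adding formate only after the first stage, and Z geometry of 24, favoured because the 2,6-disubstituted ring B is twisted out of the alkene plane and leaves stilbene-type conjugation to the 4-methoxyphenyl group and ring A.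

**Step 14**
Reactants: 25 hepta-O-methyl ether of 26
Product: 26 target heptaphenol CNP0325907.1
Conditions: BBr3 (20 equiv), CH2Cl2, −78 → 0 °C; MeOH quench
Reagents that add atoms: none
Why: Lewis-acid cleavage of all seven aryl methyl ethers (global O-demethylation) should not touch the four stereocentres, provided the temperature is kept low enough to avoid ionising the benzylic C2–O bonds.

**Compound list**

1 | 2-bromo-4,6-dimethoxybenzaldehyde | COc1cc(Br)c(C=O)c(OC)c1 | starting material
2 | 2-bromo-6-hydroxy-4-methoxybenzaldehyde | COc1cc(O)c(C=O)c(Br)c1 | intermediate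
3 | 3-bromo-2-(hydroxymethyl)-5-methoxyphenol | COc1cc(O)c(CO)c(Br)c1 | intermediate
4 | [(2-bromo-6-hydroxy-4-methoxyphenyl)methyl]triphenylphosphonium bromide | COc1cc(O)c(C[P+](c2ccccc2)(c2ccccc2)c2ccccc2)c(Br)c1.[Br-] | intermediate
5 | 4-methoxybenzoyl chloride | COc1ccc(C(Cl)=O)cc1 | starting material
6 | {2-bromo-4-methoxy-6-[(4-methoxybenzoyl)oxy]benzyl}triphenylphosphonium bromide (not isolated) | COc1ccc(C(=O)Oc2cc(OC)cc(Br)c2C[P+](c2ccccc2)(c2ccccc2)c2ccccc2)cc1.[Br-] | intermediate
7 | 4-bromo-6-methoxy-2-(4-methoxyphenyl)-1-benzofuran | COc1ccc(-c2cc3c(Br)cc(OC)cc3o2)cc1 | intermediate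
8 | 4-iodo-6-methoxy-2-(4-methoxyphenyl)-1-benzofuran | COc1ccc(-c2cc3c(I)cc(OC)cc3o2)cc1 | intermediate
9 | 4-methoxyphenylmagnesium bromide | COc1ccc([Mg]Br)cc1 | starting material
10 | 3-bromo-2-[hydroxy(4-methoxyphenyl)methyl]-5-methoxyphenol (racemic) | COc1ccc(C(O)c2c(O)cc(OC)cc2Br)cc1 | intermediate
11 | (2-bromo-6-hydroxy-4-methoxyphenyl)(4-methoxyphenyl)methanone | COc1ccc(C(=O)c2c(O)cc(OC)cc2Br)cc1 | intermediate
12 | 3-bromo-2-[1-hydroxy-1-(4-methoxyphenyl)ethyl]-5-methoxyphenol (racemic, not isolated) | COc1ccc(C(C)(O)c2c(O)cc(OC)cc2Br)cc1 | intermediate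
13 | 3-bromo-5-methoxy-2-[1-(4-methoxyphenyl)ethenyl]phenol | COc1ccc(C(=C)c2c(O)cc(OC)cc2Br)cc1 | intermediate
14 | 4-bromo-2-hydroxy-6-methoxy-3-[1-(4-methoxyphenyl)ethenyl]benzaldehyde | COc1ccc(C(=C)c2c(Br)cc(OC)c(C=O)c2O)cc1 | intermediate
15 | tert-butyl 3-bromo-6-formyl-5-methoxy-2-[1-(4-methoxyphenyl)ethenyl]phenyl carbonate | COc1ccc(C(=C)c2c(Br)cc(OC)c(C=O)c2OC(=O)OC(C)(C)C)cc1 | intermediate
16 | isothiocineole, 4,7,7-trimethyl-6-thiabicyclo[3.2.1]octane (one enantiomer; 16, 18 and 22 drawn without their configuration) | CC1CCC2CC1SC2(C)C | starting material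
17 | 4-methoxybenzyl bromide | COc1ccc(CBr)cc1 | starting material
18 | 6-(4-methoxybenzyl)-4,7,7-trimethyl-6-thiabicyclo[3.2.1]octan-6-ium trifluoromethanesulfonate | CC1CCC2CC1[S+](Cc1ccc(OC)cc1)C2(C)C.[O-]S(=O)(=O)C(F)(F)F | intermediate
19 | 3,5-dimethoxyphenylmagnesium chloride | COc1cc([Mg]Cl)cc(OC)c1 | starting material
20 | chloromagnesium 3-bromo-6-[(tert-butoxycarbonyloxy)(3,5-dimethoxyphenyl)methyl]-5-methoxy-2-[1-(4-methoxyphenyl)ethenyl]phenoxide (not isolated) | COc1ccc(C(=C)c2c(Br)cc(OC)c(C(OC(=O)OC(C)(C)C)c3cc(OC)cc(OC)c3)c2O[Mg]Cl)cc1 | intermediate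
21 | 3-bromo-6-[(3,5-dimethoxyphenyl)methylidene]-5-methoxy-2-[1-(4-methoxyphenyl)ethenyl]cyclohexa-2,4-dien-1-one, the ortho-quinone methide (not isolated) | COc1ccc(C(=C)C2=C(Br)C=C(OC)C(=Cc3cc(OC)cc(OC)c3)C2=O)cc1 | intermediate
22 | 4-methoxybenzylide of sulfonium salt 18 (not isolated) | CC1CCC2CC1[S+]([CH-]c1ccc(OC)cc1)C2(C)C | intermediate
23 | (2R,3R)-6-bromo-3-(3,5-dimethoxyphenyl)-4-methoxy-2-(4-methoxyphenyl)-7-[1-(4-methoxyphenyl)ethenyl]-2,3-dihydro-1-benzofuran | COc1ccc(C(=C)c2c(Br)cc(OC)c3c2O[C@@H](c2ccc(OC)cc2)[C@@H]3c2cc(OC)cc(OC)c2)cc1 | intermediate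
24 | Z-triarylethene: 23 whose terminal alkene carbon carries the 6-methoxy-2-(4-methoxyphenyl)-1-benzofuran-4-yl group cis to the bromoaryl ring (not isolated) | COc1ccc(/C(=C/c2cc(OC)cc3oc(-c4ccc(OC)cc4)cc23)c2c(Br)cc(OC)c3c2O[C@@H](c2ccc(OC)cc2)[C@@H]3c2cc(OC)cc(OC)c2)cc1 | intermediate
25 | hepta-O-methyl ether of 26 (ring-A dihydrobenzofuran 2S,3S; ring-B dihydrobenzofuran 2R,3R) | COc1ccc(C2=Cc3cc(OC)cc4c3[C@H](c3cc(OC)c5c(c32)O[C@@H](c2ccc(OC)cc2)[C@@H]5c2cc(OC)cc(OC)c2)[C@@H](c2ccc(OC)cc2)O4)cc1 | intermediate
26 | CNP0325907.1: dibenzo-fused cycloheptatriene bearing a 4-hydroxyphenyl group on the alkene, a (2S,3S)-2-(4-hydroxyphenyl)dihydrofuran fused to ring A through the sp3 CH, and a (2R,3R)-2-(4-hydroxyphenyl)-3-(3,5-dihydroxyphenyl)dihydrofuran fused to ring B | Oc1ccc(C2=Cc3cc(O)cc4c3[C@H](c3cc(O)c5c(c32)O[C@@H](c2ccc(O)cc2)[C@@H]5c2cc(O)cc(O)c2)[C@@H](c2ccc(O)cc2)O4)cc1 | target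

**Totals**

Total step count: 14. Longest linear sequence: 9 steps (1, 6, 7, 8, 9, 10, 12, 13, 14).

**Three steps most likely to fail**

1. Step 13 (Proposed new method). The process risks are:
 - hydride capture of the second aryl–palladium species before the slower seven-membered insertion;
 - formation of the E alkene in the first Heck stage, which cannot cyclise;
 - base-assisted C–H arylation at C3 with re-aromatisation;
 - weak facial control by the ligand.

 The fallback uses known chemistry with the bond order reversed. It sets out from 23 and 2 and returns at 25. Compound 2 is acylated (Boc2O, DMAP) to tert-butyl 3-bromo-2-formyl-5-methoxyphenyl carbonate F1. Compound 23 undergoes bromine–magnesium exchange (iPrMgCl·LiCl, THF) to the arylmagnesium chloride F2, which adds to F1 at −78 °C. Carbonate transfer and loss of tert-butyl carbonate give the ring-A ortho-quinone methide F3. This is trapped in a [4+1] annulation by the achiral ylide from dimethyl(4-methoxybenzyl)sulfonium tetrafluoroborate and LiN(SiMe3)2. The two trans products are diastereomers because the ring-B part is enantiopure, so the (2S,3S)-4-bromo-6-methoxy-2-(4-methoxyphenyl)-3-aryl-2,3-dihydro-1-benzofuran F4 would be separated by chromatography. An intramolecular 7-endo Heck reaction of F4 (Pd(OAc)2, P(o-tol)3, Et3N, DMF, 110 °C) between the ring-A bromide and the 1,1-diarylethene then closes the alkene CH–ring A bond with the ring geometry enforced and gives 25.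

2. Step 12 (Proposed new method). The process risks are:
 - decomposition of the semistabilised ylide on warming before the ortho-quinone methide has formed;
 - capture of the methide by tert-butoxide or a second aryl nucleophile;
 - loss of trans selectivity at the betaine stage;
 - insufficient facial control by the sulfide.

 The fallback is enantioselective C–H insertion of a donor/donor rhodium carbene, which is established for 2-(4-methoxyphenyl)-3-(3,5-dimethoxyphenyl)dihydrobenzofurans. It sets out from 14 and returns at 23. O-Alkylation of 14 with 17 (K2CO3, DMF) gives 4-bromo-6-methoxy-2-[(4-methoxyphenyl)methoxy]-3-[1-(4-methoxyphenyl)ethenyl]benzaldehyde F5. Addition of 19 gives the diarylmethanol F6, and MnO2 oxidation gives the diaryl ketone F7. Condensation with N2H4·H2O (AcOH, EtOH, reflux) gives the hydrazone F8. MnO2 oxidation gives the diaryldiazomethane F9. With the enantiomer of Rh2(PTAD)4 that sets C3 as R (1 mol%, CH2Cl2, −20 °C), F9 inserts into the benzylic O–CH2 bond to give the cis-(2S,3R)-dihydrobenzofuran F10. Epimerisation at C2 (CF3CO2H, CH2Cl2, 0 °C) proceeds by reversible ionisation of the C2–O bond to the 4-methoxybenzyl cation and gives the trans compound 23.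

3. Step 14. The process risks are Lewis-acid ionisation of the benzylic C2–O bonds of both dihydrobenzofurans (ring opening or epimerisation) and protonation of the electron-rich triarylethene by HBr, followed by Friedel–Crafts side reactions. The fallback sets out from 25 and returns at 26. The methyl groups are removed instead by SN2 attack of thiolate under basic aprotic conditions (NaSEt, DMF, 130 °C), which avoids any cationic intermediate; it makes no new isolated compound (F0).

**Further compounds**

F1 | step 13 | tert-butyl 3-bromo-2-formyl-5-methoxyphenyl carbonate | COc1cc(Br)c(C=O)c(OC(=O)OC(C)(C)C)c1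
F2 | step 13 | arylmagnesium chloride from 23 (MgCl in place of Br) | COc1ccc(C(=C)c2c([Mg]Cl)cc(OC)c3c2O[C@@H](c2ccc(OC)cc2)[C@@H]3c2cc(OC)cc(OC)c2)cc1
F3 | step 13 | ring-A ortho-quinone methide, 5-bromo-3-methoxy-6-(arylmethylidene)cyclohexa-2,4-dien-1-one | COc1ccc(C(=C)c2c(C=C3C(=O)C=C(OC)C=C3Br)cc(OC)c3c2O[C@@H](c2ccc(OC)cc2)[C@@H]3c2cc(OC)cc(OC)c2)cc1
F4 | step 13 | (2S,3S)-4-bromo-6-methoxy-2-(4-methoxyphenyl)-3-aryl-2,3-dihydro-1-benzofuran, aryl being the ring-B dihydrobenzofuran-6-yl unit of 23 | Brc1cc(OC)cc2c1[C@H](c1cc(OC)c3c(c1C(=C)c1ccc(OC)cc1)O[C@@H](c1ccc(OC)cc1)[C@@H]3c1cc(OC)cc(OC)c1)[C@@H](c1ccc(OC)cc1)O2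
F5 | step 12 | 4-bromo-6-methoxy-2-[(4-methoxyphenyl)methoxy]-3-[1-(4-methoxyphenyl)ethenyl]benzaldehyde | COc1ccc(COc2c(C=O)c(OC)cc(Br)c2C(=C)c2ccc(OC)cc2)cc1
F6 | step 12 | (3,5-dimethoxyphenyl)(aryl)methanol from F5 (racemic) | COc1ccc(COc2c(C(O)c3cc(OC)cc(OC)c3)c(OC)cc(Br)c2C(=C)c2ccc(OC)cc2)cc1
F7 | step 12 | (3,5-dimethoxyphenyl)(aryl)methanone from F6 | COc1ccc(COc2c(C(=O)c3cc(OC)cc(OC)c3)c(OC)cc(Br)c2C(=C)c2ccc(OC)cc2)cc1
F8 | step 12 | hydrazone of F7 | COc1ccc(COc2c(C(=NN)c3cc(OC)cc(OC)c3)c(OC)cc(Br)c2C(=C)c2ccc(OC)cc2)cc1
F9 | step 12 | diaryldiazomethane from F8 | COc1ccc(COc2c(C(=[N+]=[N-])c3cc(OC)cc(OC)c3)c(OC)cc(Br)c2C(=C)c2ccc(OC)cc2)cc1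
F10 | step 12 | (2S,3R)-cis isomer of 23 | COc1ccc(C(=C)c2c(Br)cc(OC)c3c2O[C@H](c2ccc(OC)cc2)[C@@H]3c2cc(OC)cc(OC)c2)cc1
F0 | step 14 | none | none
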